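**Plan**

- Retrosynthetic cuts, in order: the C3–O ester and the epoxide oxygen; the ring bond C7–C8; C3–C4 (dienyl–acyl); C1–C2 (aldol); the C9–CH3/C8–I pair back to a terminal alkyne.
- Enabling feature: in the ten-membered carbocycle, ring CH2 C7 is bonded to C8, the CH terminus of the E-trisubstituted C8=C9(CH3) olefin. This alkyl–alkenyl bond bears no stereocentre, so it can be made from a C7 alkylborane and a C8 alkenyl iodide. The borane comes from the vinyl end of the C4=C5(CH3)–C6=C7 diene.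
- Forward order: chain built C8–C10, then C1/C2, then C3, then C4–C7; the single ring is closed last at C7–C8; epoxide, C3 ester and free C10–OH follow.
- Stereochemistry: C10 from (S)-glyceraldehyde acetonide; C1 and C2 from an Evans syn aldol; C3 from a 1,3-anti Evans–Tishchenko reduction that also installs the C1 tiglate; C4/C5 from C3–OH-directed epoxidation.
- The (2R,3S) side chain comes from a second Evans syn aldol; both E-trisubstituted olefins come from Zr-catalysed carboalumination–iodination.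

Key step: step 16

Remark: atoms are labelled C1 (tigloyloxy carbon), C2 (isopropyl), C3 (acyloxy), C4–C5 (epoxide, CH3 on C5), C6, C7, C8=C9 (CH3 on C9), C10 (free OH) throughout; ring names use these locants; TBS = tert-butyldimethylsilyl, TES = triethylsilyl.

**Route**

Step 1
Reactants: 1 (S)-2,2-dimethyl-1,3-dioxolane-4-carbaldehyde
Product: 2 (R)-4-ethynyl-2,2-dimethyl-1,3-dioxolane
Conditions: dimethyl (1-diazo-2-oxopropyl)phosphonate, K2CO3, MeOH, 0 °C → rt
Reagents that add atoms: dimethyl (1-diazo-2-oxopropyl)phosphonate, CC(=O)C(=[N+]=[N-])P(=O)(OC)OC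
Why: The Ohira–Bestmann homologation (in situ Seyferth–Gilbert reagent, carbene 1,2-shift) turns the formyl group into a terminal alkyne under carbonate conditions mild enough that the adjacent stereocentre (future C10) should be retained.

Step 2
Reactants: 2 (R)-4-ethynyl-2,2-dimethyl-1,3-dioxolane
Product: 3 (R)-but-3-yne-1,2-diol
Conditions: p-TsOH·H2O (cat.), MeOH, rt
Reagents that add atoms: none
Why: Acid-catalysed transacetalisation to methanol frees the diol, because an acetonide next to the alkyne would be opened by the Lewis-acidic trimethylaluminium of step 4.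

Step 3
Reactants: 3 (R)-but-3-yne-1,2-diol
Product: 4 (R)-3,4-bis[(tert-butyldimethylsilyl)oxy]but-1-yne
Conditions: TBSCl, imidazole, DMF, rt
Reagents that add atoms: tert-butyldimethylsilyl chloride, CC(C)(C)[Si](C)(C)Cl
Why: Standard silyl ether formation on both hydroxyls gives a Lewis-acid-tolerant substrate and places the TBS group that C10–O keeps to the end.

Step 4
Reactants: 4 (R)-3,4-bis[(tert-butyldimethylsilyl)oxy]but-1-yne
Product: 6 (R,E)-3,4-bis[(tert-butyldimethylsilyl)oxy]-1-iodo-2-methylbut-1-ene, via alkenylalane 5 (not isolated)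
Conditions: AlMe3, Cp2ZrCl2 (cat.), H2O (1 equiv), CH2Cl2, −20 → 0 °C; then I2, THF, −20 °C
Reagents that add atoms: trimethylaluminium, C[Al](C)C; iodine, II
Why: Zirconium-catalysed Negishi carboalumination adds methyl and aluminium syn across the terminal alkyne with aluminium at the terminus, and iodinolysis with retention gives the (E)-C8 iodide and the C9 methyl in one operation.

Step 5
Reactants: 6 (R,E)-3,4-bis[(tert-butyldimethylsilyl)oxy]-1-iodo-2-methylbut-1-ene
Product: 7 (R,E)-2-[(tert-butyldimethylsilyl)oxy]-4-iodo-3-methylbut-3-en-1-ol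
Conditions: HF·pyridine, pyridine, THF, 0 °C
Reagents that add atoms: none
Why: Buffered HF·pyridine cleaves the unhindered primary TBS ether much faster than the secondary allylic one (chemoselective desilylation), exposing only the C1 hydroxyl.

Step 6
Reactants: 7 (R,E)-2-[(tert-butyldimethylsilyl)oxy]-4-iodo-3-methylbut-3-en-1-ol
Product: 8 (R,E)-2-[(tert-butyldimethylsilyl)oxy]-4-iodo-3-methylbut-3-enal
Conditions: Dess–Martin periodinane, pyridine, CH2Cl2, 0 °C; used crude
Reagents that add atoms: none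
Why: Dess–Martin oxidation under buffered, non-enolising conditions gives the α-silyloxy-β,γ-unsaturated aldehyde, which is used at once so that C10 is not epimerised and the olefin does not move into conjugation.

Step 7
Reactants: 9 prop-2-yn-1-ol
Product: 11 (E)-3-iodo-2-methylprop-2-en-1-ol, via alkenylalane 10 (not isolated)
Conditions: AlMe3, Cp2ZrCl2 (cat.), CH2Cl2, 0 °C → rt; then I2, THF, −30 °C
Reagents that add atoms: trimethylaluminium, C[Al](C)C; iodine, II
Why: Negishi carboalumination–iodination of propargyl alcohol (as its aluminium alkoxide) is the standard entry to the (E)-iodoalkene with the methyl on the internal carbon.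

Step 8
Reactants: 11 (E)-3-iodo-2-methylprop-2-en-1-ol
Product: 12 (E)-3-iodo-2-methylprop-2-enal
Conditions: MnO2, CH2Cl2, rt
Reagents that add atoms: none
Why: Manganese dioxide oxidises the allylic alcohol selectively to the enal without touching the alkenyl iodide (allylic oxidation).

Step 9
Reactants: 12 (E)-3-iodo-2-methylprop-2-enal
Product: 13 (E)-1-iodo-2-methylbuta-1,3-diene
Conditions: Ph3PCH3Br, KHMDS, THF, −78 → 0 °C; kept as a solution (volatile)
Reagents that add atoms: methyltriphenylphosphonium bromide, C[P+](c1ccccc1)(c1ccccc1)c1ccccc1.[Br-]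
Why: Wittig methylenation with the non-stabilised ylide converts the formyl group into the vinyl group (future C6=C7) and leaves the iodoalkene geometry untouched.

Step 10
Reactants: 14 (S)-4-benzyloxazolidin-2-one; 15 3-methylbutanoyl chloride
Product: 16 (S)-4-benzyl-3-(3-methylbutanoyl)oxazolidin-2-one
Conditions: Et3N, DMAP (cat.), CH2Cl2, 0 °C → rt
Reagents that add atoms: none
Why: DMAP-catalysed N-acylation of the oxazolidinone gives the imide that carries C2, its isopropyl group and C3.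

Step 11
Reactants: 16 (S)-4-benzyl-3-(3-methylbutanoyl)oxazolidin-2-one; 8 (R,E)-2-[(tert-butyldimethylsilyl)oxy]-4-iodo-3-methylbut-3-enal
Product: 18 (S)-4-benzyl-3-[(2S,3S,4R,E)-4-[(tert-butyldimethylsilyl)oxy]-3-hydroxy-6-iodo-5-methyl-2-(propan-2-yl)hex-5-enoyl]oxazolidin-2-one, via (Z)-boron enolate 17 (not isolated)
Conditions: Bu2BOTf, iPr2NEt, CH2Cl2, 0 °C; then 8, −78 → 0 °C; then pH 7 buffer, MeOH, 30% H2O2, 0 °C
Reagents that add atoms: none
Why: Evans syn aldol in which the (Z)-dibutylboron enolate reacts through a Zimmerman–Traxler chair on the face opposite the benzyl group, setting C2 (S) and C1 (S) syn, and this auxiliary control is matched with the Cornforth/polar Felkin–Anh preference of the α-silyloxy aldehyde for the anti C10/C1 relationship.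

Step 12
Reactants: 18 (S)-4-benzyl-3-[(2S,3S,4R,E)-4-[(tert-butyldimethylsilyl)oxy]-3-hydroxy-6-iodo-5-methyl-2-(propan-2-yl)hex-5-enoyl]oxazolidin-2-one
Product: 19 (2S,3S,4R,E)-4-[(tert-butyldimethylsilyl)oxy]-3-hydroxy-6-iodo-N-methoxy-N,5-dimethyl-2-(propan-2-yl)hex-5-enamide
Conditions: MeNH(OMe)·HCl, AlMe3, THF, −20 → 0 °C; Rochelle salt work-up
Reagents that add atoms: N,O-dimethylhydroxylamine hydrochloride, CNOC.Cl
Why: Weinreb transamination with the aluminium amide, assisted by the free C1 hydroxyl as its aluminium alkoxide, displaces the auxiliary without epimerising C2 and gives an acyl donor that stops at the ketone stage.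

Step 13
Reactants: 19 (2S,3S,4R,E)-4-[(tert-butyldimethylsilyl)oxy]-3-hydroxy-6-iodo-N-methoxy-N,5-dimethyl-2-(propan-2-yl)hex-5-enamide; 13 (E)-1-iodo-2-methylbuta-1,3-diene
Product: 22 (3E,6S,7S,8R,9E)-8-[(tert-butyldimethylsilyl)oxy]-7-hydroxy-10-iodo-3,9-dimethyl-6-(propan-2-yl)deca-1,3,9-trien-5-one, via dienyllithium 20 (not isolated), via dienylmagnesium bromide 21 (not isolated)
Conditions: 13, t-BuLi (2 equiv per 13), Et2O, −78 °C; MgBr2·OEt2, −78 → −40 °C; then 19 (3 equiv of 21 per 19), THF, −40 → 0 °C; sat. NH4Cl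
Reagents that add atoms: none
Why: Iodine–lithium exchange with retention, transmetalation to magnesium (so that no halogen–metal exchange occurs at the C8 iodide) and Grignard addition to the Weinreb amide give a chelated tetrahedral intermediate that releases the (E)-dienone only on work-up, one equivalent of the Grignard reagent being spent on the C1 hydroxyl.

Step 14
Reactants: 22 (3E,6S,7S,8R,9E)-8-[(tert-butyldimethylsilyl)oxy]-7-hydroxy-10-iodo-3,9-dimethyl-6-(propan-2-yl)deca-1,3,9-trien-5-one; 23 (E)-2-methylbut-2-enal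
Product: 24 (3E,5R,6R,7S,8R,9E)-8-[(tert-butyldimethylsilyl)oxy]-5-hydroxy-10-iodo-3,9-dimethyl-6-(propan-2-yl)deca-1,3,9-trien-7-yl (E)-2-methylbut-2-enoate
Conditions: SmI2 (30 mol %), 23 (excess), THF, −10 °C, dark
Reagents that add atoms: none
Why: Evans–Tishchenko reduction in which the samarium-bound hemiacetal formed from the C1 hydroxyl and tiglaldehyde delivers its hydride intramolecularly to the C3 ketone through a chair-like six-membered transition state, setting C3 1,3-anti to C1 ((5R) in this compound) while leaving the tigloyl group on C1–O and the C3 hydroxyl free.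

Step 15
Reactants: 24 (3E,5R,6R,7S,8R,9E)-8-[(tert-butyldimethylsilyl)oxy]-5-hydroxy-10-iodo-3,9-dimethyl-6-(propan-2-yl)deca-1,3,9-trien-7-yl (E)-2-methylbut-2-enoate
Product: 25 (3E,5R,6S,7S,8R,9E)-8-[(tert-butyldimethylsilyl)oxy]-10-iodo-3,9-dimethyl-6-(propan-2-yl)-5-[(triethylsilyl)oxy]deca-1,3,9-trien-7-yl (E)-2-methylbut-2-enoate
Conditions: TESOTf, 2,6-lutidine, CH2Cl2, −78 °C
Reagents that add atoms: triethylsilyl trifluoromethanesulfonate, CC[Si](CC)(CC)OS(=O)(=O)C(F)(F)F
Why: Low-temperature silyl ether formation protects the dienylic C3 alcohol without ionising it, so that neither 1,3-migration of the tiglate nor borinate formation at C3–O interferes with the ring closure.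

Step 16
Reactants: 25 (3E,5R,6S,7S,8R,9E)-8-[(tert-butyldimethylsilyl)oxy]-10-iodo-3,9-dimethyl-6-(propan-2-yl)-5-[(triethylsilyl)oxy]deca-1,3,9-trien-7-yl (E)-2-methylbut-2-enoate
Product: 27 (1S,2S,3R,4E,8E,10R)-10-[(tert-butyldimethylsilyl)oxy]-5,9-dimethyl-2-(propan-2-yl)-3-[(triethylsilyl)oxy]cyclodeca-4,8-dien-1-yl (E)-2-methylbut-2-enoate, via alkylborane 26 (not isolated)
Conditions: 9-BBN, THF, 0 °C → rt; then syringe-pump addition to Pd(dppf)Cl2·CH2Cl2 (20 mol %), AsPh3 (20 mol %), aq. K3PO4, THF/DMF, 40 °C, final ca. 1 mM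
Reagents that add atoms: none
Why: 9-BBN adds across the monosubstituted C6=C7 vinyl end of the diene with boron on C7, and after base activation the borate transmetalates to the alkenylpalladium(II) iodide formed by stereoretentive oxidative addition at C8, reductive elimination then forming C7–C8. The closest known reaction type is the intramolecular B-alkyl Suzuki–Miyaura macrocyclisation of iodoalkenyl alkyl-9-BBN compounds, used here at the small-ring end of its range. The ten-membered carbocycle closes end to end through an eleven-membered alkyl(alkenyl)palladacycle that contracts on reductive elimination. No stereocentre is created, C1, C2, C3 and C10 are spectators, and both trisubstituted olefins keep the E geometry installed by the carboalumination–iodination steps. The step needs chemoselective hydroboration, which the steric demand of 9-BBN secures because the C4=C5 olefin, the C8 iodoalkene and the tiglate are all trisubstituted, and cyclisation over oligomerisation, which slow addition to millimolar concentration and the chain-turning gauche preferences of the four contiguous substituted carbons C10–C3 should secure. dppf/AsPh3 are chosen so that reductive elimination outruns β-hydride elimination, and the temperature stays at or below 40 °C so that the E,E-cyclodeca-1,5-diene does not undergo Cope rearrangement.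

Step 17
Reactants: 27 (1S,2S,3R,4E,8E,10R)-10-[(tert-butyldimethylsilyl)oxy]-5,9-dimethyl-2-(propan-2-yl)-3-[(triethylsilyl)oxy]cyclodeca-4,8-dien-1-yl (E)-2-methylbut-2-enoate
Product: 28 (1S,2R,3R,4E,8E,10R)-10-[(tert-butyldimethylsilyl)oxy]-3-hydroxy-5,9-dimethyl-2-(propan-2-yl)cyclodeca-4,8-dien-1-yl (E)-2-methylbut-2-enoate
Conditions: HF·pyridine, pyridine, THF, 0 °C
Reagents that add atoms: none
Why: Buffered HF·pyridine removes the secondary TES ether selectively in the presence of the more hindered TBS ether (chemoselective desilylation) under conditions too mild to trigger transannular cyclisation of the 1,5-diene.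

Step 18
Reactants: 28 (1S,2R,3R,4E,8E,10R)-10-[(tert-butyldimethylsilyl)oxy]-3-hydroxy-5,9-dimethyl-2-(propan-2-yl)cyclodeca-4,8-dien-1-yl (E)-2-methylbut-2-enoate
Product: 29 (1S,2R,3S,4R,5R,8E,10R)-10-[(tert-butyldimethylsilyl)oxy]-4,5-epoxy-3-hydroxy-5,9-dimethyl-2-(propan-2-yl)cyclodec-8-en-1-yl (E)-2-methylbut-2-enoate
Conditions: VO(acac)2 (10 mol %), t-BuOOH (decane), CH2Cl2, 0 °C
Reagents that add atoms: tert-butyl hydroperoxide, CC(C)(C)OO
Why: Vanadium-catalysed hydroxyl-directed epoxidation touches only the C4=C5 olefin of the free allylic alcohol, and because A(1,3) strain with the C5 methyl holds C3–H in the olefin plane and the C3 hydroxyl on the outer face of the E-cyclodecene, oxygen should be delivered to that face to give the threo (4R,5R) epoxide.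

Step 19
Reactants: 30 (R)-4-benzyl-3-propanoyloxazolidin-2-one; 31 acetaldehyde
Product: 33 (R)-4-benzyl-3-[(2R,3S)-3-hydroxy-2-methylbutanoyl]oxazolidin-2-one, via (Z)-boron enolate 32 (not isolated)
Conditions: Bu2BOTf, iPr2NEt, CH2Cl2, 0 °C; then 31, −78 → 0 °C; then pH 7 buffer, MeOH, 30% H2O2, 0 °C
Reagents that add atoms: none
Why: Evans syn aldol of the (Z)-boron enolate through a Zimmerman–Traxler chair, the (R)-benzyl auxiliary setting the (2R,3S) configuration of the side chain.

Step 20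
Reactants: 33 (R)-4-benzyl-3-[(2R,3S)-3-hydroxy-2-methylbutanoyl]oxazolidin-2-one
Product: 35 (2R,3S)-3-hydroxy-2-methylbutanoic acid, via peroxy acid 34 (not isolated)
Conditions: LiOH, 30% H2O2, THF/H2O, 0 °C; then aq. Na2SO3; then HCl to pH 2
Reagents that add atoms: hydrogen peroxide, OO
Why: Lithium hydroperoxide attacks the exocyclic imide carbonyl selectively (auxiliary hydrolysis) and sulfite reduction of the peroxy acid gives the acid without epimerisation at C2.

Step 21
Reactants: 35 (2R,3S)-3-hydroxy-2-methylbutanoic acid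
Product: 36 (2R,3S)-3-acetoxy-2-methylbutanoic acid
Conditions: Ac2O, pyridine, DMAP (cat.), CH2Cl2, 0 °C → rt; aqueous work-up
Reagents that add atoms: acetic anhydride, CC(=O)OC(C)=O
Why: Pyridine-mediated O-acetylation of the secondary alcohol, any mixed anhydride at the carboxyl group being hydrolysed on aqueous work-up.

Step 22
Reactants: 29 (1S,2R,3S,4R,5R,8E,10R)-10-[(tert-butyldimethylsilyl)oxy]-4,5-epoxy-3-hydroxy-5,9-dimethyl-2-(propan-2-yl)cyclodec-8-en-1-yl (E)-2-methylbut-2-enoate; 36 (2R,3S)-3-acetoxy-2-methylbutanoic acid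
Product: 38 (1S,2R,3S,4R,5R,8E,10R)-10-[(tert-butyldimethylsilyl)oxy]-4,5-epoxy-5,9-dimethyl-1-[(E)-2-methylbut-2-enoyloxy]-2-(propan-2-yl)cyclodec-8-en-3-yl (2R,3S)-3-acetoxy-2-methylbutanoate, via mixed anhydride 37 (not isolated)
Conditions: 36, 2,4,6-trichlorobenzoyl chloride, Et3N, toluene, rt; then 29, DMAP, toluene, rt
Reagents that add atoms: none
Why: Yamaguchi esterification in which DMAP attacks the preformed mixed anhydride at the less hindered aliphatic carbonyl and the acylpyridinium acylates the hindered C3 hydroxyl at room temperature, conditions chosen to limit β-elimination of acetate and epimerisation at the α-carbon.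

Step 23
Reactants: 38 (1S,2R,3S,4R,5R,8E,10R)-10-[(tert-butyldimethylsilyl)oxy]-4,5-epoxy-5,9-dimethyl-1-[(E)-2-methylbut-2-enoyloxy]-2-(propan-2-yl)cyclodec-8-en-3-yl (2R,3S)-3-acetoxy-2-methylbutanoate
Product: 39 (1S,2S,3S,4R,5R,8E,10R)-4,5-epoxy-10-hydroxy-5,9-dimethyl-1-[(E)-2-methylbut-2-enoyloxy]-2-(propan-2-yl)cyclodec-8-en-3-yl (2R,3S)-3-acetoxy-2-methylbutanoate
Conditions: HF·pyridine, pyridine, THF, 0 °C → rt
Reagents that add atoms: none
Why: Pyridine-buffered HF·pyridine cleaves the C10 TBS ether (fluoride desilylation) under weakly acidic conditions that should neither open the epoxide nor let the C1 tiglate migrate to the C10 hydroxyl.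

**Compound list**

1 | (S)-2,2-dimethyl-1,3-dioxolane-4-carbaldehyde | O=C[C@@H]1COC(C)(C)O1 | starting material
2 | (R)-4-ethynyl-2,2-dimethyl-1,3-dioxolane | C#C[C@@H]1COC(C)(C)O1 | intermediate
3 | (R)-but-3-yne-1,2-diol | C#C[C@@H](O)CO | intermediate
4 | (R)-3,4-bis[(tert-butyldimethylsilyl)oxy]but-1-yne | C#C[C@@H](O[Si](C)(C)C(C)(C)C)CO[Si](C)(C)C(C)(C)C | intermediate
5 | (E)-alkenyl(dimethyl)alane from 4 (AlMe2 on C8, CH3 on C9) | C[Al](C)/C=C(\C)[C@@H](O[Si](C)(C)C(C)(C)C)CO[Si](C)(C)C(C)(C)C | intermediate (not isolated)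
6 | (R,E)-3,4-bis[(tert-butyldimethylsilyl)oxy]-1-iodo-2-methylbut-1-ene | I/C=C(\C)[C@@H](O[Si](C)(C)C(C)(C)C)CO[Si](C)(C)C(C)(C)C | intermediate
7 | (R,E)-2-[(tert-butyldimethylsilyl)oxy]-4-iodo-3-methylbut-3-en-1-ol | I/C=C(\C)[C@@H](O[Si](C)(C)C(C)(C)C)CO | intermediate
8 | (R,E)-2-[(tert-butyldimethylsilyl)oxy]-4-iodo-3-methylbut-3-enal | I/C=C(\C)[C@@H](O[Si](C)(C)C(C)(C)C)C=O | intermediate
9 | prop-2-yn-1-ol (propargyl alcohol) | C#CCO | starting material
10 | (E)-alkenyl(dimethyl)alane of propargyl alcohol, as its dimethylaluminium alkoxide | C[Al](C)/C=C(\C)CO[Al](C)C | intermediate (not isolated)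
11 | (E)-3-iodo-2-methylprop-2-en-1-ol | I/C=C(\C)CO | intermediate
12 | (E)-3-iodo-2-methylprop-2-enal | I/C=C(\C)C=O | intermediate
13 | (E)-1-iodo-2-methylbuta-1,3-diene | I/C=C(\C)C=C | intermediate
14 | (S)-4-benzyloxazolidin-2-one | O=C1OC[C@H](Cc2ccccc2)N1 | starting material
15 | 3-methylbutanoyl chloride | CC(C)CC(Cl)=O | starting material
16 | (S)-4-benzyl-3-(3-methylbutanoyl)oxazolidin-2-one | CC(C)CC(=O)N1[C@@H](Cc2ccccc2)COC1=O | intermediate
17 | (Z)-dibutylboron enolate of 16 | CC(C)/C=C(\OB(CCCC)CCCC)N1[C@@H](Cc2ccccc2)COC1=O | intermediate (not isolated)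
18 | (S)-4-benzyl-3-[(2S,3S,4R,E)-4-[(tert-butyldimethylsilyl)oxy]-3-hydroxy-6-iodo-5-methyl-2-(propan-2-yl)hex-5-enoyl]oxazolidin-2-one | I/C=C(\C)[C@@H](O[Si](C)(C)C(C)(C)C)[C@@H](O)[C@H](C(C)C)C(=O)N1[C@@H](Cc2ccccc2)COC1=O | intermediate
19 | (2S,3S,4R,E)-4-[(tert-butyldimethylsilyl)oxy]-3-hydroxy-6-iodo-N-methoxy-N,5-dimethyl-2-(propan-2-yl)hex-5-enamide | I/C=C(\C)[C@@H](O[Si](C)(C)C(C)(C)C)[C@@H](O)[C@H](C(C)C)C(=O)N(C)OC | intermediate
20 | (E)-(2-methylbuta-1,3-dien-1-yl)lithium | [Li]/C=C(\C)C=C | intermediate (not isolated)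
21 | (E)-(2-methylbuta-1,3-dien-1-yl)magnesium bromide | Br[Mg]/C=C(\C)C=C | intermediate (not isolated)
22 | (3E,6S,7S,8R,9E)-8-[(tert-butyldimethylsilyl)oxy]-7-hydroxy-10-iodo-3,9-dimethyl-6-(propan-2-yl)deca-1,3,9-trien-5-one | I/C=C(\C)[C@@H](O[Si](C)(C)C(C)(C)C)[C@@H](O)[C@H](C(C)C)C(=O)/C=C(\C)C=C | intermediate
23 | (E)-2-methylbut-2-enal (tiglaldehyde) | C/C=C(\C)C=O | starting material
24 | (3E,5R,6R,7S,8R,9E)-8-[(tert-butyldimethylsilyl)oxy]-5-hydroxy-10-iodo-3,9-dimethyl-6-(propan-2-yl)deca-1,3,9-trien-7-yl (E)-2-methylbut-2-enoate | I/C=C(\C)[C@@H](O[Si](C)(C)C(C)(C)C)[C@@H](OC(=O)/C(C)=C/C)[C@H](C(C)C)[C@H](O)/C=C(\C)C=C | intermediate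
25 | (3E,5R,6S,7S,8R,9E)-8-[(tert-butyldimethylsilyl)oxy]-10-iodo-3,9-dimethyl-6-(propan-2-yl)-5-[(triethylsilyl)oxy]deca-1,3,9-trien-7-yl (E)-2-methylbut-2-enoate | I/C=C(\C)[C@@H](O[Si](C)(C)C(C)(C)C)[C@@H](OC(=O)/C(C)=C/C)[C@H](C(C)C)[C@H](O[Si](CC)(CC)CC)/C=C(\C)C=C | intermediate
26 | B-alkyl-9-BBN of 25 (9-borabicyclo[3.3.1]nonan-9-yl on C7, C6 now CH2) | I/C=C(\C)[C@@H](O[Si](C)(C)C(C)(C)C)[C@@H](OC(=O)/C(C)=C/C)[C@H](C(C)C)[C@H](O[Si](CC)(CC)CC)/C=C(\C)CCB1C2CCCC1CCC2 | intermediate (not isolated)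
27 | (1S,2S,3R,4E,8E,10R)-10-[(tert-butyldimethylsilyl)oxy]-5,9-dimethyl-2-(propan-2-yl)-3-[(triethylsilyl)oxy]cyclodeca-4,8-dien-1-yl (E)-2-methylbut-2-enoate | C/C=C(\C)C(=O)O[C@H]1[C@H](C(C)C)[C@H](O[Si](CC)(CC)CC)/C=C(\C)CC/C=C(\C)[C@H]1O[Si](C)(C)C(C)(C)C | intermediate
28 | (1S,2R,3R,4E,8E,10R)-10-[(tert-butyldimethylsilyl)oxy]-3-hydroxy-5,9-dimethyl-2-(propan-2-yl)cyclodeca-4,8-dien-1-yl (E)-2-methylbut-2-enoate | C/C=C(\C)C(=O)O[C@H]1[C@H](C(C)C)[C@H](O)/C=C(\C)CC/C=C(\C)[C@H]1O[Si](C)(C)C(C)(C)C | intermediate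
29 | (1S,2R,3S,4R,5R,8E,10R)-10-[(tert-butyldimethylsilyl)oxy]-4,5-epoxy-3-hydroxy-5,9-dimethyl-2-(propan-2-yl)cyclodec-8-en-1-yl (E)-2-methylbut-2-enoate | C/C=C(\C)C(=O)O[C@H]1[C@H](C(C)C)[C@H](O)[C@H]2O[C@]2(C)CC/C=C(\C)[C@H]1O[Si](C)(C)C(C)(C)C | intermediate
30 | (R)-4-benzyl-3-propanoyloxazolidin-2-one | CCC(=O)N1[C@H](Cc2ccccc2)COC1=O | starting material
31 | acetaldehyde | CC=O | starting material
32 | (Z)-dibutylboron enolate of 30 | C/C=C(\OB(CCCC)CCCC)N1[C@H](Cc2ccccc2)COC1=O | intermediate (not isolated)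
33 | (R)-4-benzyl-3-[(2R,3S)-3-hydroxy-2-methylbutanoyl]oxazolidin-2-one | O=C([C@H](C)[C@H](C)O)N1[C@H](Cc2ccccc2)COC1=O | intermediate
34 | (2R,3S)-3-hydroxy-2-methylbutaneperoxoic acid | OOC(=O)[C@H](C)[C@H](C)O | intermediate (not isolated)
35 | (2R,3S)-3-hydroxy-2-methylbutanoic acid | OC(=O)[C@H](C)[C@H](C)O | intermediate
36 | (2R,3S)-3-acetoxy-2-methylbutanoic acid | OC(=O)[C@H](C)[C@H](C)OC(C)=O | intermediate
37 | (2R,3S)-3-acetoxy-2-methylbutanoic 2,4,6-trichlorobenzoic anhydride | O=C(OC(=O)c1c(Cl)cc(Cl)cc1Cl)[C@H](C)[C@H](C)OC(C)=O | intermediate (not isolated)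
38 | (1S,2R,3S,4R,5R,8E,10R)-10-[(tert-butyldimethylsilyl)oxy]-4,5-epoxy-5,9-dimethyl-1-[(E)-2-methylbut-2-enoyloxy]-2-(propan-2-yl)cyclodec-8-en-3-yl (2R,3S)-3-acetoxy-2-methylbutanoate | C/C=C(\C)C(=O)O[C@H]1[C@H](C(C)C)[C@H](OC(=O)[C@H](C)[C@H](C)OC(C)=O)[C@H]2O[C@]2(C)CC/C=C(\C)[C@H]1O[Si](C)(C)C(C)(C)C | intermediate
39 | (1S,2S,3S,4R,5R,8E,10R)-4,5-epoxy-10-hydroxy-5,9-dimethyl-1-[(E)-2-methylbut-2-enoyloxy]-2-(propan-2-yl)cyclodec-8-en-3-yl (2R,3S)-3-acetoxy-2-methylbutanoate | C/C=C(\C)C(=O)O[C@H]1[C@H](C(C)C)[C@H](OC(=O)[C@H](C)[C@H](C)OC(C)=O)[C@H]2O[C@]2(C)CC/C=C(\C)[C@H]1O | target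

**Step count and risks**

Total steps: 23. Longest linear sequence: 16 (steps 1–6, 11–18, 22, 23).

Steps most likely to fail:

1. Step 16. The strained ten-membered ring may form too slowly, so that intermolecular coupling (oligomers), β-hydride elimination from the C7 alkylpalladium or protodeboronation take over. Fallback: setting out from 25, hydroboration with 9-BBN (through 26) followed by NaBO3 oxidation would give the C7 primary alcohol F1. Iodination (I2, PPh3, imidazole) would give the primary alkyl iodide F2. Zinc dust/LiCl in THF should insert selectively into the sp3 C–I bond to give the alkylzinc iodide F3. This would be added slowly at high dilution to Pd2(dba)3/SPhos in THF, so that the same C7–C8 bond closes by intramolecular Negishi coupling without aqueous base, coming back to the route at 27.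

2. Step 14. Tiglaldehyde may fail as hydride donor: hemiacetal formation at the hindered C1 hydroxyl may be slow, and retro-aldol cleavage of the β-hydroxy ketone or reductive coupling of the enal may compete. Fallback: setting out from 22, hydroxyl-directed reduction with Me4NBH(OAc)3 (MeCN/AcOH, −30 °C) would give the 1,3-anti diol F4. Silylation of the less hindered allylic C3 hydroxyl (TESCl, imidazole, CH2Cl2, −20 °C) would give the C3 triethylsilyl ether with free C1 hydroxyl F5. Acylation of that hydroxyl with commercial tigloyl chloride (DMAP, pyridine, 40 °C) comes back to the route at 25.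

3. Step 22. The activated β-acetoxy acyl donor may lose acetic acid by β-elimination or epimerise at its α-carbon before the hindered C3 hydroxyl is acylated. Fallback: setting out from 35 and 29, the order of acetylation and esterification is reversed. Double silylation of 35 (TESCl, imidazole, DMF) would give the silyl ester silyl ether F6, whose silyl ester is cleaved with K2CO3 in aqueous MeOH to the β-silyloxy acid F7. Yamaguchi activation would give the mixed anhydride F8, and coupling with 29 the C3 ester F9. Buffered HF·pyridine at 0 °C would remove only the side-chain TES group to give the side-chain alcohol F10 (C10 still TBS-protected), and acetylation (Ac2O, pyridine, DMAP) comes back to the route at 38.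

**Further compounds**

F1 | step 16 | (3E,5R,6S,7S,8R,9E)-8-[(tert-butyldimethylsilyl)oxy]-1-hydroxy-10-iodo-3,9-dimethyl-6-(propan-2-yl)-5-[(triethylsilyl)oxy]deca-3,9-dien-7-yl (E)-2-methylbut-2-enoate | I/C=C(\C)[C@@H](O[Si](C)(C)C(C)(C)C)[C@@H](OC(=O)/C(C)=C/C)[C@H](C(C)C)[C@H](O[Si](CC)(CC)CC)/C=C(\C)CCO
F2 | step 16 | (3E,5R,6S,7S,8R,9E)-8-[(tert-butyldimethylsilyl)oxy]-1,10-diiodo-3,9-dimethyl-6-(propan-2-yl)-5-[(triethylsilyl)oxy]deca-3,9-dien-7-yl (E)-2-methylbut-2-enoate | I/C=C(\C)[C@@H](O[Si](C)(C)C(C)(C)C)[C@@H](OC(=O)/C(C)=C/C)[C@H](C(C)C)[C@H](O[Si](CC)(CC)CC)/C=C(\C)CCI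
F3 | step 16 | C7 alkylzinc iodide derived from F2 | I/C=C(\C)[C@@H](O[Si](C)(C)C(C)(C)C)[C@@H](OC(=O)/C(C)=C/C)[C@H](C(C)C)[C@H](O[Si](CC)(CC)CC)/C=C(\C)CC[Zn]I
F4 | step 14 | (3E,5R,6R,7S,8R,9E)-8-[(tert-butyldimethylsilyl)oxy]-10-iodo-3,9-dimethyl-6-(propan-2-yl)deca-1,3,9-triene-5,7-diol | I/C=C(\C)[C@@H](O[Si](C)(C)C(C)(C)C)[C@@H](O)[C@H](C(C)C)[C@H](O)/C=C(\C)C=C
F5 | step 14 | (3E,5R,6S,7S,8R,9E)-8-[(tert-butyldimethylsilyl)oxy]-10-iodo-3,9-dimethyl-6-(propan-2-yl)-5-[(triethylsilyl)oxy]deca-1,3,9-trien-7-ol | I/C=C(\C)[C@@H](O[Si](C)(C)C(C)(C)C)[C@@H](O)[C@H](C(C)C)[C@H](O[Si](CC)(CC)CC)/C=C(\C)C=C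
F6 | step 22 | triethylsilyl (2R,3S)-2-methyl-3-[(triethylsilyl)oxy]butanoate | CC[Si](CC)(CC)OC(=O)[C@H](C)[C@H](C)O[Si](CC)(CC)CC
F7 | step 22 | (2R,3S)-2-methyl-3-[(triethylsilyl)oxy]butanoic acid | OC(=O)[C@H](C)[C@H](C)O[Si](CC)(CC)CC
F8 | step 22 | (2R,3S)-2-methyl-3-[(triethylsilyl)oxy]butanoic 2,4,6-trichlorobenzoic anhydride | O=C(OC(=O)c1c(Cl)cc(Cl)cc1Cl)[C@H](C)[C@H](C)O[Si](CC)(CC)CC
F9 | step 22 | (1S,2R,3S,4R,5R,8E,10R)-10-[(tert-butyldimethylsilyl)oxy]-4,5-epoxy-5,9-dimethyl-1-[(E)-2-methylbut-2-enoyloxy]-2-(propan-2-yl)cyclodec-8-en-3-yl (2R,3S)-2-methyl-3-[(triethylsilyl)oxy]butanoate | C/C=C(\C)C(=O)O[C@H]1[C@H](C(C)C)[C@H](OC(=O)[C@H](C)[C@H](C)O[Si](CC)(CC)CC)[C@H]2O[C@]2(C)CC/C=C(\C)[C@H]1O[Si](C)(C)C(C)(C)C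
F10 | step 22 | (1S,2R,3S,4R,5R,8E,10R)-10-[(tert-butyldimethylsilyl)oxy]-4,5-epoxy-5,9-dimethyl-1-[(E)-2-methylbut-2-enoyloxy]-2-(propan-2-yl)cyclodec-8-en-3-yl (2R,3S)-3-hydroxy-2-methylbutanoate | C/C=C(\C)C(=O)O[C@H]1[C@H](C(C)C)[C@H](OC(=O)[C@H](C)[C@H](C)O)[C@H]2O[C@]2(C)CC/C=C(\C)[C@H]1O[Si](C)(C)C(C)(C)C
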